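**Retrosynthetic overview**
1. Xanthohumol 16 ⇐ tris-MOM chalcone 15 (global acetal cleavage) ⇐ saturated ketone 12 (α,β-dehydrogenation sets the E-alkene).
2. Key disconnection: the Cβ–aryl bond of 12, made from a palladium homoenolate (nucleophilic ketone β-carbon, from cyclopropanol 9) and aryl bromide 10; both carbons are electrophilic in ordinary chemistry.
3. Cyclopropanol 9 ⇐ ring A aryllithium + cyclopropanone (from hemiacetal 6), so the whole C3 bridge arrives as one unit.
4. Ring A pattern ⇐ two successive directed ortho-metalations of bis-MOM 5-methoxyresorcinol: prenyl first (between the two OMOM groups), then the carbinol carbon (between OMe and OMOM).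
5. No ring is built: rings A and B come intact from 1 and 10, and the bought cyclopropane of 6 is opened in the key step.

Assumption: xanthohumol has no stereocentre, so the single stereoisomer asked for is the (E)-alkene; 3, 6 and 10 are taken as catalogue compounds.

**Step 1**
Reactants: 1 5-methoxybenzene-1,3-diol
Product: 2 1-methoxy-3,5-bis(methoxymethoxy)benzene
Conditions: NaH, MOMCl, DMF, 0 °C → rt
Reagents that add atoms: chloromethyl methyl ether (MOMCl), COCCl
Why: Double Williamson-type O-alkylation of the two phenoxides (MOM protection) gives the base-stable, strongly ortho-directing acetal groups needed for steps 2 and 3; no stereocentre is formed.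

**Step 2**
Reactants: 2 1-methoxy-3,5-bis(methoxymethoxy)benzene; 3 1-bromo-3-methylbut-2-ene (prenyl bromide)
Product: 5 5-methoxy-1,3-bis(methoxymethoxy)-2-(3-methylbut-2-en-1-yl)benzene, via aryllithium 4 (not isolated)
Conditions: n-BuLi, THF, 0 °C → rt; then CuI (10 mol %), 3, −78 °C → rt
Reagents that add atoms: none
Why: Directed ortho-metalation takes the one ring hydrogen flanked by both OMOM groups (doubly chelated, favoured over the two sites next to the weaker OMe director), and copper-catalysed SN2 allylation of aryllithium 4 by the primary allylic bromide installs the linear prenyl group; no stereocentre is formed.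

**Step 3**
Reactants: 5 5-methoxy-1,3-bis(methoxymethoxy)-2-(3-methylbut-2-en-1-yl)benzene; 6 1-ethoxycyclopropan-1-ol
Product: 9 1-[6-methoxy-2,4-bis(methoxymethoxy)-3-(3-methylbut-2-en-1-yl)phenyl]cyclopropan-1-ol, via aryllithium 7 (not isolated), via cyclopropanone 8 (not isolated)
Conditions: n-BuLi, TMEDA, THF, 0 °C; then 6/MeMgBr (1:1, premixed in THF at 0 °C), 0 °C → rt; aq NH4Cl
Reagents that add atoms: none
Why: A second directed ortho-metalation can only take one of the two symmetry-equivalent ring hydrogens between OMe and OMOM, and aryllithium 7 adds to the strained, non-enolisable carbonyl of cyclopropanone 8 released from the bromomagnesium salt of hemiacetal 6 (Salaün-type cyclopropanol synthesis); the new carbinol carbon is not stereogenic.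

**Step 4**
Reactants: 9 1-[6-methoxy-2,4-bis(methoxymethoxy)-3-(3-methylbut-2-en-1-yl)phenyl]cyclopropan-1-ol; 10 1-bromo-4-(methoxymethoxy)benzene
Product: 12 1-[6-methoxy-2,4-bis(methoxymethoxy)-3-(3-methylbut-2-en-1-yl)phenyl]-3-[4-(methoxymethoxy)phenyl]propan-1-one, via palladium homoenolate 11 (not isolated)
Conditions: Pd(OAc)2 (5 mol %), XPhos (10 mol %), Cs2CO3, toluene, 80 °C
Reagents that add atoms: none
Why: Palladium-catalysed ring-opening cross-coupling of a cyclopropanol (ketone homoenolate arylation), in which oxidative addition of 10 to zerovalent palladium, alkoxide exchange and strain-driven β-carbon elimination give homoenolate 11, whose ketone β-carbon is now the nucleophilic partner and is joined to the electrophilic ipso carbon of the aryl bromide by reductive elimination; no stereocentre is formed.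

**Step 5**
Reactants: 12 1-[6-methoxy-2,4-bis(methoxymethoxy)-3-(3-methylbut-2-en-1-yl)phenyl]-3-[4-(methoxymethoxy)phenyl]propan-1-one
Product: 15 (E)-1-[6-methoxy-2,4-bis(methoxymethoxy)-3-(3-methylbut-2-en-1-yl)phenyl]-3-[4-(methoxymethoxy)phenyl]prop-2-en-1-one, via lithium enolate 13 (not isolated), via sulfilimine 14 (not isolated)
Conditions: LiN(i-Pr)2, THF, −78 °C; then PhS(Cl)=N-t-Bu, −78 °C
Reagents that add atoms: none
Why: Mukaiyama dehydrogenation, in which enolate 13 is sulfenylated at carbon by N-tert-butylbenzenesulfinimidoyl chloride and sulfilimine 14 undergoes an intramolecular syn-elimination that places the aroyl and aryl groups trans, which sets the (E)-alkene, the only stereo-element of the target.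

**Step 6**
Reactants: 15 (E)-1-[6-methoxy-2,4-bis(methoxymethoxy)-3-(3-methylbut-2-en-1-yl)phenyl]-3-[4-(methoxymethoxy)phenyl]prop-2-en-1-one
Product: 16 xanthohumol
Conditions: 3 M aq HCl, MeOH, rt
Reagents that add atoms: none
Why: Acid-catalysed acetal exchange with methanol cleaves all three MOM ethers at room temperature, mild enough that the (E)-enone is neither isomerised nor closed to the flavanone and the prenyl group does not cyclise onto the neighbouring phenol.

**Compound list**
1 | 5-methoxybenzene-1,3-diol (5-methoxyresorcinol) | COc1cc(O)cc(O)c1 | starting material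
2 | 1-methoxy-3,5-bis(methoxymethoxy)benzene | COCOc1cc(OC)cc(OCOC)c1 | intermediate
3 | 1-bromo-3-methylbut-2-ene (prenyl bromide) | CC(C)=CCBr | starting material
4 | [4-methoxy-2,6-bis(methoxymethoxy)phenyl]lithium (not isolated) | [Li]c1c(OCOC)cc(OC)cc1OCOC | intermediate
5 | 5-methoxy-1,3-bis(methoxymethoxy)-2-(3-methylbut-2-en-1-yl)benzene | COc1cc(OCOC)c(CC=C(C)C)c(OCOC)c1 | intermediate
6 | 1-ethoxycyclopropan-1-ol (cyclopropanone ethyl hemiacetal) | CCOC1(O)CC1 | starting material
7 | [6-methoxy-2,4-bis(methoxymethoxy)-3-(3-methylbut-2-en-1-yl)phenyl]lithium (not isolated) | COc1cc(OCOC)c(CC=C(C)C)c(OCOC)c1[Li] | intermediate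
8 | cyclopropanone (not isolated) | O=C1CC1 | intermediate
9 | 1-[6-methoxy-2,4-bis(methoxymethoxy)-3-(3-methylbut-2-en-1-yl)phenyl]cyclopropan-1-ol | COc1cc(OCOC)c(CC=C(C)C)c(OCOC)c1C1(O)CC1 | intermediate
10 | 1-bromo-4-(methoxymethoxy)benzene | COCOc1ccc(Br)cc1 | starting material
11 | {3-[6-methoxy-2,4-bis(methoxymethoxy)-3-(3-methylbut-2-en-1-yl)phenyl]-3-oxopropyl}[4-(methoxymethoxy)phenyl]palladium, the palladium homoenolate (XPhos on palladium not drawn; not isolated) | COCOc1ccc([Pd]CCC(=O)c2c(OC)cc(OCOC)c(CC=C(C)C)c2OCOC)cc1 | intermediate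
12 | 1-[6-methoxy-2,4-bis(methoxymethoxy)-3-(3-methylbut-2-en-1-yl)phenyl]-3-[4-(methoxymethoxy)phenyl]propan-1-one | COCOc1ccc(CCC(=O)c2c(OC)cc(OCOC)c(CC=C(C)C)c2OCOC)cc1 | intermediate
13 | lithium (Z)-enolate of 12 (not isolated) | [Li]O/C(=C\Cc1ccc(OCOC)cc1)c1c(OC)cc(OCOC)c(CC=C(C)C)c1OCOC | intermediate
14 | 2-(N-tert-butyl-S-phenylsulfilimidoyl) derivative of 12 (racemic at carbon and sulfur; not isolated) | COCOc1ccc(CC(C(=O)c2c(OC)cc(OCOC)c(CC=C(C)C)c2OCOC)S(=NC(C)(C)C)c2ccccc2)cc1 | intermediate
15 | (E)-1-[6-methoxy-2,4-bis(methoxymethoxy)-3-(3-methylbut-2-en-1-yl)phenyl]-3-[4-(methoxymethoxy)phenyl]prop-2-en-1-one (tris-MOM xanthohumol) | COCOc1ccc(/C=C/C(=O)c2c(OC)cc(OCOC)c(CC=C(C)C)c2OCOC)cc1 | intermediate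
16 | xanthohumol, (E)-1-[2,4-dihydroxy-6-methoxy-3-(3-methylbut-2-en-1-yl)phenyl]-3-(4-hydroxyphenyl)prop-2-en-1-one | COc1cc(O)c(CC=C(C)C)c(O)c1C(=O)/C=C/c1ccc(O)cc1 | target

**Totals**
Total steps: 6. Longest linear sequence: 6 (1 → 2 → 5 → 9 → 12 → 15 → 16), with 3, 6 and 10 bought.

**Steps most likely to fail**

Step 3. n-BuLi may deprotonate the benzylic/allylic CH2 of the prenyl group instead of the ring, and the hindered aryllithium 7 may add sluggishly to 8. The fallback sets out from 5 and returns at 9. Bromination of the only free, highly activated ring position with NBS in MeCN at 0 °C gives 2-bromo-1-methoxy-3,5-bis(methoxymethoxy)-4-(3-methylbut-2-en-1-yl)benzene F1. Bromine–lithium exchange (t-BuLi, THF, −78 °C), which cannot touch the prenyl CH2, followed by ClCO2Me gives methyl 6-methoxy-2,4-bis(methoxymethoxy)-3-(3-methylbut-2-en-1-yl)benzoate F2. A Kulinkovich cyclopropanation of this ester (EtMgBr, Ti(Oi-Pr)4, THF, rt) then delivers cyclopropanol 9.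

Step 4. Homoenolate 11 can lose a β-hydride to give the aryl vinyl ketone, the caesium alkoxide of the hindered carbinol may exchange slowly, and base may open 9 to the ethyl ketone. The fallback sets out from 9 and returns at 15, bypassing 12 and step 5. It makes the β-hydride path productive: oxidative ring opening of 9 (Pd(OAc)2 cat., pyridine, O2, toluene, 80 °C) gives 1-[6-methoxy-2,4-bis(methoxymethoxy)-3-(3-methylbut-2-en-1-yl)phenyl]prop-2-en-1-one F3. This is used crude in a Mizoroki–Heck reaction with 10 (Pd(OAc)2, P(o-tol)3, Et3N, DMF, 100 °C) to give the (E)-chalcone 15 directly.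

Step 5. Enolisation of the hindered ketone may be incomplete, and the product enone may be attacked under the basic conditions. The fallback sets out from 12 and returns at 15. Soft enolisation (TMSOTf, Et3N, CH2Cl2, 0 °C) gives the (Z)-trimethylsilyl enol ether of 12 F4. Saegusa–Ito oxidation of this enol ether (Pd(OAc)2, MeCN, rt) gives 15.

**Further compounds**
F1 | step 3 | 2-bromo-1-methoxy-3,5-bis(methoxymethoxy)-4-(3-methylbut-2-en-1-yl)benzene | COc1cc(OCOC)c(CC=C(C)C)c(OCOC)c1Br
F2 | step 3 | methyl 6-methoxy-2,4-bis(methoxymethoxy)-3-(3-methylbut-2-en-1-yl)benzoate | COC(=O)c1c(OC)cc(OCOC)c(CC=C(C)C)c1OCOC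
F3 | step 4 | 1-[6-methoxy-2,4-bis(methoxymethoxy)-3-(3-methylbut-2-en-1-yl)phenyl]prop-2-en-1-one | C=CC(=O)c1c(OC)cc(OCOC)c(CC=C(C)C)c1OCOC
F4 | step 5 | (Z)-trimethylsilyl enol ether of 12 | C[Si](C)(C)O/C(=C\Cc1ccc(OCOC)cc1)c1c(OC)cc(OCOC)c(CC=C(C)C)c1OCOC
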